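**Strategy.** The C30 diene is twofold-symmetric: two trans-decalin halves (ring A C1–C5/C10, ring B C5–C10, C8=C9) joined by C11–C11′. Each half is built on an enantioenriched ring A ketone whose C5 carbonyl, flanked by quaternary C4 and C10, cannot enolise. In the key step the only possible enolate (C8, next to the C9 ketone) adds to vinyltriphenylphosphonium bromide, and the resulting C6 ylide closes ring B by intramolecular Wittig olefination at C5. α-Face hydrogenation then sets the trans ring fusion. The C9 ketone becomes an enol triflate; two triflates are stitched to a two-carbon linchpin and the central alkene is reduced.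

Key step: step 7

Numbering used for each half: ring A = C1, C2, C3, C4 (gem-dimethyl), C5, C10 (methyl); ring B = C5, C6, C7, C8 (methyl), C9, C10; C11 = CH2 on C9; primes mark the second half.

Assumption: (R)-t-Bu-PHOX is taken to deliver (R)-5, the mirror-image ligand being associated with the (S)-series of 2-allyl-2-alkylcyclohexanones. Any residual minor enantiomer should end mainly in the heterochiral diastereomer of 19, which is to be removed at that stage.

Step 1
Reactants: 1 2,2,6-trimethylcyclohexan-1-one; 2 allyl chloroformate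
Product: 4 allyl 2,6,6-trimethylcyclohex-1-en-1-yl carbonate, via lithium enolate 3 (not isolated)
Conditions: LiHMDS, THF, 0 °C; then 2, −78 °C
Reagents that add atoms: allyl chloroformate 2, C=CCOC(=O)Cl
Why: Ketone 1 has a single α-hydrogen, so one tetrasubstituted enolate forms and its O-acylation by the chloroformate (enolate O-acylation) should give the allyl enol carbonate.

Step 2
Reactants: 4 allyl 2,6,6-trimethylcyclohex-1-en-1-yl carbonate
Product: 5 (2R)-2,6,6-trimethyl-2-(prop-2-en-1-yl)cyclohexan-1-one
Conditions: Pd2(dba)3 (cat., zerovalent palladium), (R)-t-Bu-PHOX (cat.), THF, 25 °C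
Reagents that add atoms: none
Why: Decarboxylative asymmetric allylic alkylation (Tsuji allylation): ionisation and loss of CO2 give an allylpalladium enolate, and C–C bond formation inside the chiral P,N-ligand sphere should set the quaternary C10 centre as R.

Step 3
Reactants: 5 (2R)-2,6,6-trimethyl-2-(prop-2-en-1-yl)cyclohexan-1-one
Product: 6 (2R)-2,6,6-trimethyl-2-[(1E)-prop-1-en-1-yl]cyclohexan-1-one
Conditions: RuHCl(CO)(PPh3)3 (cat.), toluene, 80 °C
Reagents that add atoms: none
Why: Ruthenium hydride olefin isomerisation (hydrometalation, β-hydride elimination) should move the terminal alkene to the more stable internal E-alkene and stop there because C10 is quaternary.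

Step 4
Reactants: 6 (2R)-2,6,6-trimethyl-2-[(1E)-prop-1-en-1-yl]cyclohexan-1-one
Product: 8 (1R)-1,3,3-trimethyl-2-oxocyclohexane-1-carbaldehyde, via secondary ozonide 7 (not isolated)
Conditions: O3, CH2Cl2, −78 °C; then Me2S, −78 → 25 °C
Reagents that add atoms: ozone, O=[O+][O-]
Why: Ozonolysis with reductive work-up should cleave the propenyl group to the C9 aldehyde, which cannot enolise or epimerise at the quaternary C10.

Step 5
Reactants: 8 (1R)-1,3,3-trimethyl-2-oxocyclohexane-1-carbaldehyde; 9 ethylmagnesium bromide
Product: 10 (2R)-2-(1-hydroxypropyl)-2,6,6-trimethylcyclohexan-1-one (both carbinol epimers)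
Conditions: EtMgBr, THF, −78 °C; then aq. NH4Cl
Reagents that add atoms: ethylmagnesium bromide 9, CC[Mg]Br
Why: Grignard addition should occur only at the aldehyde because the C5 ketone is shielded by two quaternary neighbours; the low temperature suppresses retro-aldol cleavage, and the carbinol configuration is irrelevant since it is oxidised next.

Step 6
Reactants: 10 (2R)-2-(1-hydroxypropyl)-2,6,6-trimethylcyclohexan-1-one
Product: 11 (2R)-2,6,6-trimethyl-2-propanoylcyclohexan-1-one
Conditions: Dess–Martin periodinane, CH2Cl2, 0 → 25 °C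
Reagents that add atoms: none
Why: Dess–Martin oxidation under neutral conditions should give the 1,3-diketone without retro-Claisen cleavage at the quaternary C10.

Step 7
Reactants: 11 (2R)-2,6,6-trimethyl-2-propanoylcyclohexan-1-one; 12 vinyltriphenylphosphonium bromide
Product: 14 (8aS)-2,5,5,8a-tetramethyl-3,5,6,7,8,8a-hexahydronaphthalen-1(2H)-one (both C2 epimers), via phosphorus ylide 13 (not isolated)
Conditions: NaH, THF, 0 °C; then 12 (1.1 equiv), THF–DMF, 25 → 80 °C
Reagents that add atoms: vinyltriphenylphosphonium bromide 12, C=C[P+](c1ccccc1)(c1ccccc1)c1ccccc1.[Br-]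
Why: NaH can deprotonate 11 only at C8, because the C5 carbonyl of ring A lies between the quaternary carbons C4 and C10 and has no α-hydrogen; the enolate adds through carbon to the vinylphosphonium salt (conjugate addition, new C7–C8 bond) and gives the non-stabilised ylide 13 at C6. The ylide carbon then attacks the C5 carbonyl and the oxaphosphetane collapses to Ph3PO and the C5=C6 double bond, which closes ring B (C5–C6–C7–C8–C9–C10) in a 6-exo-trig mode with respect to the C5=O bond. The closest known reaction type is the cycloalkene annulation of keto enolates with vinylphosphonium salts (conjugate addition followed by intramolecular Wittig olefination). The step needs olefination at C5 and not at C9, which ring size secures because attack of C6 on C9 would give a cyclobutene, and it needs a persistent ylide, which is expected because the phosphonium C–H is more acidic than the remaining C8–H. The only new stereocentre, C8, forms without control and is erased in step 9, the C10 centre is untouched, and the C5=C6 alkene is the handle from which C5 is set in step 8. The main risk is steric shielding of the C5 carbonyl, which intramolecular delivery and heating are meant to overcome.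

Step 8
Reactants: 14 (8aS)-2,5,5,8a-tetramethyl-3,5,6,7,8,8a-hexahydronaphthalen-1(2H)-one
Product: 15 (4aS,8aS)-2,5,5,8a-tetramethyl-3,4,4a,5,6,7,8,8a-octahydronaphthalen-1(2H)-one (both C2 epimers)
Conditions: H2 (5 bar), Pd/C, EtOAc–AcOH, 25 °C
Reagents that add atoms: none
Why: Heterogeneous catalytic hydrogenation should deliver hydrogen to the α-face of the C5=C6 bond, anti to the axial C10 methyl and the axial C4 methyl, which sets C5 as S (trans ring fusion) and leaves the hindered C9 ketone intact.

Step 9
Reactants: 15 (4aS,8aS)-2,5,5,8a-tetramethyl-3,4,4a,5,6,7,8,8a-octahydronaphthalen-1(2H)-one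
Product: 17 (4aS,8aS)-2,5,5,8a-tetramethyl-3,4,4a,5,6,7,8,8a-octahydronaphthalen-1-yl trifluoromethanesulfonate, via potassium enolate 16 (not isolated)
Conditions: KHMDS, THF, −78 → 0 °C; then PhNTf2, −78 → 25 °C
Reagents that add atoms: N-phenylbis(trifluoromethanesulfonimide), O=S(=O)(N(c1ccccc1)S(=O)(=O)C(F)(F)F)C(F)(F)F
Why: The C9 ketone can enolise only toward C8 (C10 is quaternary), so enolate O-triflation should give the tetrasubstituted C8=C9 enol triflate as a single regioisomer, whichever C8 epimer is used.

Step 10
Reactants: 17 (4aS,8aS)-2,5,5,8a-tetramethyl-3,4,4a,5,6,7,8,8a-octahydronaphthalen-1-yl trifluoromethanesulfonate (2 equiv); 18 (E)-1,2-bis(tributylstannyl)ethene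
Product: 19 1,1'-[(E)-ethene-1,2-diyl]bis[(4aS,8aS)-2,5,5,8a-tetramethyl-3,4,4a,5,6,7,8,8a-octahydronaphthalene]
Conditions: Pd2(dba)3 (cat., zerovalent palladium), AsPh3, NMP, 70 °C
Reagents that add atoms: (E)-1,2-bis(tributylstannyl)ethene 18, CCCC[Sn](CCCC)(CCCC)/C=C/[Sn](CCCC)(CCCC)CCCC
Why: A double Stille coupling (oxidative addition into the vinyl triflate, transmetalation, reductive elimination, twice) should join both C9 carbons to the two-carbon linchpin with retention of the E geometry and so install C11 and C11′ in one operation.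

Step 11
Reactants: 19 1,1'-[(E)-ethene-1,2-diyl]bis[(4aS,8aS)-2,5,5,8a-tetramethyl-3,4,4a,5,6,7,8,8a-octahydronaphthalene]
Product: 20 1,1'-(ethane-1,2-diyl)bis[(4aS,8aS)-2,5,5,8a-tetramethyl-3,4,4a,5,6,7,8,8a-octahydronaphthalene]
Conditions: TsNHNH2 (excess), NaOAc, DME–H2O, reflux
Reagents that add atoms: none
Why: Diimide reduction transfers H2 in a concerted syn fashion to the least substituted double bond, so the central disubstituted C11=C11′ alkene should be saturated without migration while the two tetrasubstituted C8=C9 alkenes stay untouched.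

Compound list
1 | 2,2,6-trimethylcyclohexan-1-one | CC1CCCC(C)(C)C1=O | starting material
2 | allyl chloroformate | C=CCOC(=O)Cl | starting material
3 | lithium 2,6,6-trimethylcyclohex-1-en-1-olate | [Li+].[O-]C1=C(C)CCCC1(C)C | intermediate
4 | allyl 2,6,6-trimethylcyclohex-1-en-1-yl carbonate | C=CCOC(=O)OC1=C(C)CCCC1(C)C | intermediate
5 | (2R)-2,6,6-trimethyl-2-(prop-2-en-1-yl)cyclohexan-1-one | C=CC[C@@]1(C)CCCC(C)(C)C1=O | intermediate
6 | (2R)-2,6,6-trimethyl-2-[(1E)-prop-1-en-1-yl]cyclohexan-1-one | C/C=C/[C@@]1(C)CCCC(C)(C)C1=O | intermediate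
7 | 3-methyl-5-[(1R)-1,3,3-trimethyl-2-oxocyclohexyl]-1,2,4-trioxolane (secondary ozonide) | CC1OOC(O1)[C@@]2(C)CCCC(C)(C)C2=O | intermediate
8 | (1R)-1,3,3-trimethyl-2-oxocyclohexane-1-carbaldehyde | O=C[C@@]1(C)CCCC(C)(C)C1=O | intermediate
9 | ethylmagnesium bromide | CC[Mg]Br | starting material
10 | (2R)-2-(1-hydroxypropyl)-2,6,6-trimethylcyclohexan-1-one (carbinol epimers) | CCC(O)[C@@]1(C)CCCC(C)(C)C1=O | intermediate
11 | (2R)-2,6,6-trimethyl-2-propanoylcyclohexan-1-one | CCC(=O)[C@@]1(C)CCCC(C)(C)C1=O | intermediate
12 | vinyltriphenylphosphonium bromide | C=C[P+](c1ccccc1)(c1ccccc1)c1ccccc1.[Br-] | starting material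
13 | triphenyl{3-methyl-4-oxo-4-[(1R)-1,3,3-trimethyl-2-oxocyclohexyl]butylidene}-λ5-phosphane (C6 ylide) | CC(CC=P(c1ccccc1)(c1ccccc1)c1ccccc1)C(=O)[C@@]2(C)CCCC(C)(C)C2=O | intermediate
14 | (8aS)-2,5,5,8a-tetramethyl-3,5,6,7,8,8a-hexahydronaphthalen-1(2H)-one (C2 epimers) | O=C1C(C)CC=C2C(C)(C)CCC[C@]12C | intermediate
15 | (4aS,8aS)-2,5,5,8a-tetramethyl-3,4,4a,5,6,7,8,8a-octahydronaphthalen-1(2H)-one (C2 epimers) | O=C1C(C)CC[C@H]2C(C)(C)CCC[C@]12C | intermediate
16 | potassium (4aS,8aS)-2,5,5,8a-tetramethyl-3,4,4a,5,6,7,8,8a-octahydronaphthalen-1-olate | [K+].[O-]C1=C(C)CC[C@H]2C(C)(C)CCC[C@]12C | intermediate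
17 | (4aS,8aS)-2,5,5,8a-tetramethyl-3,4,4a,5,6,7,8,8a-octahydronaphthalen-1-yl trifluoromethanesulfonate | FC(F)(F)S(=O)(=O)OC1=C(C)CC[C@H]2C(C)(C)CCC[C@]12C | intermediate
18 | (E)-1,2-bis(tributylstannyl)ethene | CCCC[Sn](CCCC)(CCCC)/C=C/[Sn](CCCC)(CCCC)CCCC | starting material
19 | 1,1'-[(E)-ethene-1,2-diyl]bis[(4aS,8aS)-2,5,5,8a-tetramethyl-3,4,4a,5,6,7,8,8a-octahydronaphthalene] | CC1=C(/C=C/C3=C(C)CC[C@H]4C(C)(C)CCC[C@]34C)[C@@]2(C)CCCC(C)(C)[C@@H]2CC1 | intermediate
20 | 1,1'-(ethane-1,2-diyl)bis[(4aS,8aS)-2,5,5,8a-tetramethyl-3,4,4a,5,6,7,8,8a-octahydronaphthalene] | CC1=C(CCC2=C(C)CC[C@H]3C(C)(C)CCC[C@]23C)[C@@]2(C)CCCC(C)(C)[C@@H]2CC1 | target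

Total step count: 11. Longest linear sequence: 11 steps (1 → 20; step 10 uses two molecules of 17).

Steps most likely to fail, with fallbacks

Step 7. The intramolecular Wittig olefination may stall at the encumbered C5 carbonyl, so that the ylide is lost by protonation or retro-conjugate addition before ring B closes. The fallback closes the same bond reductively. Setting out from 11, C8-allylation (LDA, allyl bromide, THF, −78 °C) should give (2R)-2,6,6-trimethyl-2-(2-methylpent-4-enoyl)cyclohexan-1-one F1. Ozonolysis (O3, CH2Cl2, −78 °C; Me2S) should then give the keto aldehyde 3-methyl-4-oxo-4-[(1R)-1,3,3-trimethyl-2-oxocyclohexyl]butanal F2. An intramolecular McMurry coupling of the C6 aldehyde with the C5 ketone (TiCl3, Zn–Cu, DME, reflux, high dilution; low-valent titanium) should form the C5=C6 bond and return to the route at 14. The C9 ketone cannot reach either partner through a strain-free ring; should it be partly reduced, it would be re-oxidised.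

Step 11. The central alkene of 19 is shielded on both faces by the C8 methyls and the C10 substituents, so diimide may disproportionate faster than it reduces and the reduction may stay incomplete. The fallback leaves the two-directional endgame at 17 and joins two allylic halves instead. Methoxycarbonylation of 17 (Pd(OAc)2, dppp, CO, MeOH, Et3N, DMF, 70 °C) should give methyl (4aS,8aS)-2,5,5,8a-tetramethyl-3,4,4a,5,6,7,8,8a-octahydronaphthalene-1-carboxylate F3. DIBAL-H (CH2Cl2, −78 °C) should give [(4aS,8aS)-2,5,5,8a-tetramethyl-3,4,4a,5,6,7,8,8a-octahydronaphthalen-1-yl]methanol F4, and PBr3 (Et2O, 0 °C) the primary allylic bromide (4aS,8aS)-1-(bromomethyl)-2,5,5,8a-tetramethyl-3,4,4a,5,6,7,8,8a-octahydronaphthalene F5. Reductive homocoupling with Cp2TiCl (trivalent titanium, generated from Cp2TiCl2 and Mn dust, THF, 25 °C) should join C11 to C11′ at the unhindered primary termini and come back to the route at 20.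

Step 8. Hydrogen uptake at the shielded trisubstituted C5=C6 bond may be slow, and the alkene may migrate on the metal surface or add hydrogen with poor facial selectivity. The fallback replaces surface syn-addition by a stepwise radical reduction of 14: Mn(dpm)3 (trivalent manganese), PhSiH3, t-BuOOH, i-PrOH, 25 °C. Hydrogen-atom transfer to C6 gives the tertiary C5 radical, which should be quenched axially from the α-face under product-stability control to give the trans-fused 15, where the route is rejoined. This fallback makes no new compound (F0).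

Further compounds
F1 | step 7 | (2R)-2,6,6-trimethyl-2-(2-methylpent-4-enoyl)cyclohexan-1-one | C=CCC(C)C(=O)[C@@]1(C)CCCC(C)(C)C1=O
F2 | step 7 | 3-methyl-4-oxo-4-[(1R)-1,3,3-trimethyl-2-oxocyclohexyl]butanal | O=CCC(C)C(=O)[C@@]1(C)CCCC(C)(C)C1=O
F3 | step 11 | methyl (4aS,8aS)-2,5,5,8a-tetramethyl-3,4,4a,5,6,7,8,8a-octahydronaphthalene-1-carboxylate | COC(=O)C1=C(C)CC[C@H]2C(C)(C)CCC[C@]12C
F4 | step 11 | [(4aS,8aS)-2,5,5,8a-tetramethyl-3,4,4a,5,6,7,8,8a-octahydronaphthalen-1-yl]methanol | OCC1=C(C)CC[C@H]2C(C)(C)CCC[C@]12C
F5 | step 11 | (4aS,8aS)-1-(bromomethyl)-2,5,5,8a-tetramethyl-3,4,4a,5,6,7,8,8a-octahydronaphthalene | BrCC1=C(C)CC[C@H]2C(C)(C)CCC[C@]12C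
F0 | step 8 | none | none
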